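**Retrosynthetic overview**
1. Target ⇒ benzyl-protected (R)-tridec-4-en-2-yl acetate: one final hydrogenation saturates C4=C5 and frees the phenol.
2. C4=C5 ⇒ cross-metathesis of an (R)-homoallylic acetate with dec-1-ene.
3. Key C2–C3 bond and the only stereocentre ⇒ asymmetric allylboration of (3-benzyloxy-5-methoxyphenyl)acetaldehyde with a pinene-derived allylborane.
4. Aldehyde ⇒ 2-arylethanol ⇒ styrene ⇒ 3-benzyloxy-5-methoxybenzaldehyde ⇒ 3,5-dimethoxybenzaldehyde (mono-demethylation, benzylation).
5. No ring is formed; the benzene ring is bought.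

Assumption: the [C@H] centre of the given SMILES is (R) (O > CH2Ar > undecyl > H); protonation states that change only on aqueous work-up are not counted as separate compounds.

**Step 1**
Reactants: 1 3,5-dimethoxybenzaldehyde
Product: 2 3-hydroxy-5-methoxybenzaldehyde
Conditions: NaSEt (2 equiv), DMF, 150 °C, 1–2 h; then 1 M HCl
Reagents that add atoms: none
Why: SN2 O-demethylation of an aryl methyl ether by thiolate stops after one cleavage because the phenoxide formed makes the second aryloxide a far poorer leaving group.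

**Step 2**
Reactants: 2 3-hydroxy-5-methoxybenzaldehyde
Product: 3 3-(benzyloxy)-5-methoxybenzaldehyde
Conditions: BnBr (1.1 equiv), K2CO3 (1.5 equiv), DMF, rt → 50 °C
Reagents that add atoms: benzyl bromide BrCc1ccccc1
Why: Williamson ether synthesis on the phenoxide; the non-enolisable aldehyde is inert to carbonate.

**Step 3**
Reactants: 3 3-(benzyloxy)-5-methoxybenzaldehyde
Product: 4 1-(benzyloxy)-3-ethenyl-5-methoxybenzene
Conditions: Ph3PCH3Br (1.3 equiv), KOtBu (1.25 equiv), THF, 0 °C → rt
Reagents that add atoms: methyltriphenylphosphonium bromide C[P+](c1ccccc1)(c1ccccc1)c1ccccc1.[Br-]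
Why: Wittig methylenation of a non-enolisable aryl aldehyde with an unstabilised ylide is fast and clean.

**Step 4**
Reactants: 4 1-(benzyloxy)-3-ethenyl-5-methoxybenzene
Product: 6 2-[3-(benzyloxy)-5-methoxyphenyl]ethan-1-ol, via trialkylborane 5 (not isolated)
Conditions: 9-BBN (1.3 equiv, 0.5 M in THF), 0 °C → rt; then 3 M NaOH, 30% H2O2, 0 °C → rt
Reagents that add atoms: 9-borabicyclo[3.3.1]nonane B1C2CCCC1CCC2 (boron cage, present in 5 only); hydrogen peroxide OO (hydroxyl oxygen of 6)
Why: hydroboration–oxidation with the bulky 9-BBN places boron on the terminal carbon of the styrene (>98:2) and the C–B bond is oxidised to C–OH by alkaline peroxide.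

**Step 5**
Reactants: 6 2-[3-(benzyloxy)-5-methoxyphenyl]ethan-1-ol
Product: 7 2-[3-(benzyloxy)-5-methoxyphenyl]acetaldehyde
Conditions: Dess–Martin periodinane (1.2 equiv), NaHCO3 (3 equiv), CH2Cl2, 0 °C → rt, 1 h; Na2S2O3/NaHCO3 wash; used crude at once
Reagents that add atoms: none
Why: Dess–Martin oxidation stops at the aldehyde under neutral, buffered, anhydrous conditions, which suits the easily enolised arylacetaldehyde.

**Step 6 (key step)**
Reactants: 7 2-[3-(benzyloxy)-5-methoxyphenyl]acetaldehyde
Product: 9 (2R)-1-[3-(benzyloxy)-5-methoxyphenyl]pent-4-en-2-ol, via borinate ester 8 (not isolated)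
Conditions: (+)-Ipc2BOMe (from (−)-α-pinene, 1.5 equiv), allylMgBr (1.4 equiv), Et2O, 0 °C → rt, Mg salts filtered off; then 7, Et2O/pentane, −100 → −78 °C; then 3 M NaOH, 30% H2O2, rt
Reagents that add atoms: allylmagnesium bromide C=CC[Mg]Br (the three allyl carbons); (+)-B-methoxydiisopinocampheylborane COB([C@H]1C[C@H]2C[C@@H]([C@@H]1C)C2(C)C)[C@H]1C[C@H]2C[C@@H]([C@@H]1C)C2(C)C (boron and Ipc groups, present in 8 only)
Why: Brown asymmetric allylboration (carbonyl allylation) runs through a closed six-membered chair transition state in which the isopinocampheyl groups of the (−)-α-pinene series direct allyl to the Re face of the aldehyde, giving the (R)-carbinol (ArCH2 outranks allyl) in typically 90–96% ee, and at −100 °C addition outruns enolisation of 7.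

**Step 7**
Reactants: 9 (2R)-1-[3-(benzyloxy)-5-methoxyphenyl]pent-4-en-2-ol
Product: 10 (2R)-1-[3-(benzyloxy)-5-methoxyphenyl]pent-4-en-2-yl acetate
Conditions: Ac2O (2 equiv), pyridine (3 equiv), DMAP (5 mol%), CH2Cl2, 0 °C → rt
Reagents that add atoms: acetic anhydride CC(=O)OC(C)=O
Why: DMAP-catalysed O-acylation breaks no bond at the stereocentre (retention), and with the phenol masked as its benzyl ether only the secondary alcohol is acetylated.

**Step 8**
Reactants: 10 (2R)-1-[3-(benzyloxy)-5-methoxyphenyl]pent-4-en-2-yl acetate; 11 dec-1-ene (4 equiv)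
Product: 12 (2R,4E)-1-[3-(benzyloxy)-5-methoxyphenyl]tridec-4-en-2-yl acetate (E major; the E/Z mixture is carried on)
Conditions: second-generation Grubbs catalyst RuCl2(=CHPh)(PCy3)(H2IMes) (5 mol%), CH2Cl2, 40 °C, argon sweep
Reagents that add atoms: none
Why: olefin cross-metathesis of two unhindered terminal alkenes is driven by loss of ethene and by the excess of dec-1-ene, and the alkene geometry does not matter because the double bond is hydrogenated next.

**Step 9**
Reactants: 12 (2R,4E)-1-[3-(benzyloxy)-5-methoxyphenyl]tridec-4-en-2-yl acetate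
Product: 14 (2R)-1-(3-hydroxy-5-methoxyphenyl)tridecan-2-yl acetate, via saturated benzyl ether 13 (not isolated)
Conditions: H2 (1 atm), 10% Pd/C, EtOAc, rt
Reagents that add atoms: none
Why: heterogeneous catalytic hydrogenation saturates the alkene and then hydrogenolyses the aryl benzyl ether, while the secondary acetate, which is neither benzylic nor allylic, and the stereocentre are untouched.

**Compound list**
1 | 3,5-dimethoxybenzaldehyde | COc1cc(C=O)cc(OC)c1 | starting material
2 | 3-hydroxy-5-methoxybenzaldehyde | COc1cc(O)cc(C=O)c1 | intermediate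
3 | 3-(benzyloxy)-5-methoxybenzaldehyde | COc1cc(C=O)cc(OCc2ccccc2)c1 | intermediate
4 | 1-(benzyloxy)-3-ethenyl-5-methoxybenzene | COc1cc(C=C)cc(OCc2ccccc2)c1 | intermediate
5 | 9-{2-[3-(benzyloxy)-5-methoxyphenyl]ethyl}-9-borabicyclo[3.3.1]nonane (not isolated) | COc1cc(CCB2C3CCCC2CCC3)cc(OCc2ccccc2)c1 | intermediate
6 | 2-[3-(benzyloxy)-5-methoxyphenyl]ethan-1-ol | COc1cc(CCO)cc(OCc2ccccc2)c1 | intermediate
7 | 2-[3-(benzyloxy)-5-methoxyphenyl]acetaldehyde | COc1cc(CC=O)cc(OCc2ccccc2)c1 | intermediate
8 | (2R)-1-[3-(benzyloxy)-5-methoxyphenyl]pent-4-en-2-yl diisopinocampheylborinate, Ipc groups of the (−)-α-pinene series (not isolated) | C=CC[C@H](Cc1cc(OC)cc(OCc2ccccc2)c1)OB([C@H]1C[C@H]2C[C@@H]([C@@H]1C)C2(C)C)[C@H]1C[C@H]2C[C@@H]([C@@H]1C)C2(C)C | intermediate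
9 | (2R)-1-[3-(benzyloxy)-5-methoxyphenyl]pent-4-en-2-ol | C=CC[C@H](Cc1cc(OC)cc(OCc2ccccc2)c1)O | intermediate
10 | (2R)-1-[3-(benzyloxy)-5-methoxyphenyl]pent-4-en-2-yl acetate | C=CC[C@H](Cc1cc(OC)cc(OCc2ccccc2)c1)OC(C)=O | intermediate
11 | dec-1-ene | C=CCCCCCCCC | starting material
12 | (2R,4E)-1-[3-(benzyloxy)-5-methoxyphenyl]tridec-4-en-2-yl acetate (E drawn; E/Z mixture) | CCCCCCCC/C=C/C[C@H](Cc1cc(OC)cc(OCc2ccccc2)c1)OC(C)=O | intermediate
13 | (2R)-1-[3-(benzyloxy)-5-methoxyphenyl]tridecan-2-yl acetate (not isolated) | CCCCCCCCCCC[C@H](Cc1cc(OC)cc(OCc2ccccc2)c1)OC(C)=O | intermediate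
14 | (2R)-1-(3-hydroxy-5-methoxyphenyl)tridecan-2-yl acetate | CCCCCCCCCCC[C@H](Cc1cc(O)cc(OC)c1)OC(C)=O | target

**Totals**
Total step count: 9. Longest linear sequence: 9 steps (1 → 14); dec-1-ene 11 enters at step 8.

**Three steps most likely to fail**

Step 1. The thiolate works at 150 °C next to a free aldehyde, so thiolate–aldehyde side reactions or incomplete cleavage can lower the yield. The fallback sets out from 1 and comes back at 3, bypassing 2. Compound 1 is acetalised with ethylene glycol (TsOH cat., toluene, Dean–Stark) to 2-(3,5-dimethoxyphenyl)-1,3-dioxolane F1. One methyl ether is then cleaved with NaSEt in DMF at 150 °C to give 3-(1,3-dioxolan-2-yl)-5-methoxyphenol F2. Benzylation (BnBr, K2CO3, DMF) gives 2-[3-(benzyloxy)-5-methoxyphenyl]-1,3-dioxolane F3, and the acetal is hydrolysed (1 M HCl, THF, rt) to 3.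

Step 5. The arylacetaldehyde 7 enolises, self-condenses and air-oxidises easily, so the oxidation and isolation may give poor recovery. The fallback sets out from 3 and comes back at 7, bypassing 4 to 6. A Wittig reaction of 3 with (methoxymethyl)triphenylphosphonium chloride and KOtBu in THF at 0 °C gives the enol ether 1-(benzyloxy)-3-methoxy-5-(2-methoxyethenyl)benzene F4 as an E/Z mixture. F4 can be stored and is hydrolysed (2 M HCl, THF, 0 °C → rt) to 7 just before the allylboration.

Step 6. The key allylboration uses an enolisable aldehyde, the enantiomeric excess may fall short of 95%, and isopinocampheol must be separated from 9. The fallback sets out from 6 and comes back at 9, merging steps 5 and 6. It is an iridium-catalysed transfer-hydrogenative carbonyl allylation at the alcohol oxidation level (Krische allylation): 6, allyl acetate (10 equiv), [Ir(cod)Cl]2 (2.5 mol%), (R)-BINAP (5 mol%), 4-chloro-3-nitrobenzoic acid (10 mol%), Cs2CO3 (20 mol%), THF, 100 °C. The alcohol is dehydrogenated on the metal to 7, which is allylated as it forms and never accumulates; the fallback makes no new compound (F0). The ligand must be the antipode that gives Re-face addition. I expect this to be (R)-BINAP from the trend I recall for CH2-substituted aldehydes, but I am not certain of it. The first run is therefore checked by chiral HPLC against 9 from step 6, and (S)-BINAP is used if the sense is reversed.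

**Further compounds**
F1 | step 1 | 2-(3,5-dimethoxyphenyl)-1,3-dioxolane | COc1cc(OC)cc(C2OCCO2)c1
F2 | step 1 | 3-(1,3-dioxolan-2-yl)-5-methoxyphenol | COc1cc(O)cc(C2OCCO2)c1
F3 | step 1 | 2-[3-(benzyloxy)-5-methoxyphenyl]-1,3-dioxolane | COc1cc(OCc2ccccc2)cc(C2OCCO2)c1
F4 | step 5 | 1-(benzyloxy)-3-methoxy-5-(2-methoxyethenyl)benzene (E/Z mixture) | COC=Cc1cc(OC)cc(OCc2ccccc2)c1
F0 | step 6 | none | none
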